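**Retrosynthetic overview**

1. 13 ⇒ 11 + 4 MeI (12). The strategy rests on one feature: in each outer ring (ring A with butanoyl, ring C with acetyl) the sp3 C(CH3)2 carbon lies between two O-bearing ring carbons and is the single unsubstituted CH of an acylphloroglucinol ring, whereas central ring B is a hexasubstituted benzene (one acyl, three OH, two CH2) with no CH. The four C–CH3 bonds are therefore made last.
2. 11 ⇒ symmetrical dimer 7 + iminium salt 4 + 2,4,6-trihydroxyacetophenone 8 (ring B–CH2–ring C bond, Mannich/ortho-quinone methide transfer).
3. 7 ⇒ 2 × butanoylphloroglucinol 3 + 4 (ring A–CH2–ring B bond; the first bridge gives a symmetrical product, so only the second bridging is unsymmetrical). 3 ⇒ phloroglucinol 1 + butanoyl chloride 2.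
4. Ring order: no ring is built. The three six-membered carbocycles are bought as benzene rings, joined B–A and then B–C, and rings A and C are dearomatised in the last step.

Key step: step 4

Remark on the chemistry: 13 is drawn as the enol tautomer of the target SMILES; the dearomatised rings are equilibrating β-triketone enols. Mannich bases 5 and 9 are drawn as free amines, although in the acetate-buffered medium they are partly ammonium phenoxide zwitterions.

**Route**

Step 1
Reactants: 1 phloroglucinol (benzene-1,3,5-triol); 2 butanoyl chloride
Product: 3 1-(2,4,6-trihydroxyphenyl)butan-1-one (butanoylphloroglucinol)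
Conditions: AlCl3 (4 equiv), CH2Cl2/MeNO2, 0 °C to 40 °C; then ice/aq HCl
Reagents that add atoms: butanoyl chloride (2), CCCC(Cl)=O
Why: Friedel–Crafts C-acylation of the symmetrical triphenol should stop at the monoketone with one equivalent of acid chloride, because the chelated aryl ketone–AlCl3 complex is deactivated and any aryl ester formed first is converted to the ketone by Fries rearrangement under the same conditions.

Step 2
Reactants: 3 butanoylphloroglucinol (4 equiv); 4 N,N-dimethylmethyleneiminium iodide (1 equiv)
Product: 7 bis(3-butanoyl-2,4,6-trihydroxyphenyl)methane, via Mannich base 5 (not isolated), via ortho-quinone methide 6 (not isolated)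
Conditions: NaOAc (1.1 equiv), MeCN, 0 °C to rt; then 80 °C; aq HCl work-up, excess 3 recovered
Reagents that add atoms: N,N-dimethylmethyleneiminium iodide (4), C=[N+](C)C.[I-]
Why: Mannich aminomethylation at one of the two equivalent free ring carbons of 3 gives 5, which on warming loses dimethylamine to ortho-quinone methide 6, and Friedel–Crafts-type conjugate addition of the excess 3 to the exocyclic CH2 with re-aromatisation should give the symmetrical dimer, the excess of 3 keeping double aminomethylation and capture of 6 by 7 low.

Step 3
Reactants: 7 bis(3-butanoyl-2,4,6-trihydroxyphenyl)methane; 4 N,N-dimethylmethyleneiminium iodide (0.9 equiv); 8 2,4,6-trihydroxyacetophenone (anhydrous, 5 equiv)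
Product: 11 1-[3-({3-[(3-acetyl-2,4,6-trihydroxyphenyl)methyl]-5-butanoyl-2,4,6-trihydroxyphenyl}methyl)-2,4,6-trihydroxyphenyl]butan-1-one (all-aromatic trimer), via Mannich base 9 (not isolated), via ortho-quinone methide 10 (not isolated)
Conditions: 4 (0.9 equiv), NaOAc (1 equiv), MeCN, 0 °C to rt; then 8 (5 equiv), 60 °C; aq HCl work-up, 7 and 8 recovered
Reagents that add atoms: N,N-dimethylmethyleneiminium iodide (4), C=[N+](C)C.[I-]
Why: The same Mannich aminomethylation–amine elimination–conjugate addition sequence is applied to one of the two equivalent free CH positions of 7 with less than one equivalent of iminium salt, and the ortho-quinone methide 10 released on warming should be intercepted at C3 of the large excess of 8, which is added only after the iminium salt has been consumed so that 8 itself is not aminomethylated.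

Step 4
Reactants: 11 all-aromatic trimer; 12 iodomethane (4.0 equiv)
Product: 13 2-butanoyl-6-({3-[(5-acetyl-2,4-dihydroxy-3,3-dimethyl-6-oxocyclohexa-1,4-dien-1-yl)methyl]-5-butanoyl-2,4,6-trihydroxyphenyl}methyl)-3,5-dihydroxy-4,4-dimethylcyclohexa-2,5-dien-1-one (target)
Conditions: NaOMe (8 equiv), degassed MeOH, Ar, 0 °C, slow addition of MeI, then rt; cold aq HCl to pH 2; crystallisation
Reagents that add atoms: iodomethane (12), CI
Why: In methanolic NaOMe 11 is a polyphenoxide, and rings A and C each attack iodomethane in an SN2 reaction through their one unsubstituted ring carbon (the CH between two O-bearing carbons); loss of the ring proton returns an aromatic, more electron-rich methylphloroglucinol phenoxide, which is methylated again at the same carbon to give the quaternary C(CH3)2 centre and a cross-conjugated cyclohexadienone, four C–CH3 bonds in all. The closest known reaction is the NaOMe/MeI gem-dimethylation of monomeric acylphloroglucinols to acylfilicinic acids, an alkylative dearomatisation of phenoxides. No ring is closed and no stereocentre is created, since each new sp3 carbon carries two identical methyl groups. The step needs C- over O-methylation, attack at the free CH and then at the C–CH3 carbon of rings A and C in preference to any CH2-bearing ring carbon, and a stop after two methyl groups per outer ring. C-selectivity should come from sodium phenoxides that are hydrogen-bonded in methanol reacting with a soft iodide electrophile; site selectivity from sterics, since every bridge-bearing carbon is shielded by the diarylmethane CH2 and its fully substituted neighbouring ring and ring B has no CH at all; and the stop from the product rings being delocalised β-triketone enolates of low nucleophilicity together with the limit of four equivalents of iodomethane. Low temperature and short reaction time are chosen to keep retro-Michael opening of the methylene bridges by alkoxide slow.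

**Compound list**

1 | phloroglucinol (benzene-1,3,5-triol) | Oc1cc(O)cc(O)c1 | starting material
2 | butanoyl chloride | CCCC(Cl)=O | starting material
3 | 1-(2,4,6-trihydroxyphenyl)butan-1-one (butanoylphloroglucinol) | CCCC(=O)c1c(O)cc(O)cc1O | intermediate
4 | N,N-dimethylmethyleneiminium iodide | C=[N+](C)C.[I-] | starting material
5 | 1-{3-[(dimethylamino)methyl]-2,4,6-trihydroxyphenyl}butan-1-one (Mannich base of 3) | CCCC(=O)c1c(O)cc(O)c(CN(C)C)c1O | intermediate
6 | 2-butanoyl-3,5-dihydroxy-6-methylidenecyclohexa-2,4-dien-1-one (ortho-quinone methide from 5) | CCCC(=O)C1=C(O)C=C(O)C(=C)C1=O | intermediate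
7 | bis(3-butanoyl-2,4,6-trihydroxyphenyl)methane (symmetrical dimer) | CCCC(=O)c1c(O)cc(O)c(Cc2c(O)cc(O)c(C(=O)CCC)c2O)c1O | intermediate
8 | 2,4,6-trihydroxyacetophenone | CC(=O)c1c(O)cc(O)cc1O | starting material
9 | 1-[3-({3-butanoyl-5-[(dimethylamino)methyl]-2,4,6-trihydroxyphenyl}methyl)-2,4,6-trihydroxyphenyl]butan-1-one (mono-Mannich base of 7) | CCCC(=O)c1c(O)cc(O)c(Cc2c(O)c(CN(C)C)c(O)c(C(=O)CCC)c2O)c1O | intermediate
10 | ortho-quinone methide from 9 (ring B as a butanoyl-dihydroxy-methylidene-cyclohexadienone after loss of dimethylamine) | CCCC(=O)c1c(O)cc(O)c(CC2=C(O)C(=C)C(=O)C(C(=O)CCC)=C2O)c1O | intermediate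
11 | 1-[3-({3-[(3-acetyl-2,4,6-trihydroxyphenyl)methyl]-5-butanoyl-2,4,6-trihydroxyphenyl}methyl)-2,4,6-trihydroxyphenyl]butan-1-one (all-aromatic trimer) | CCCC(=O)c1c(O)cc(O)c(Cc2c(O)c(Cc3c(O)cc(O)c(C(C)=O)c3O)c(O)c(C(=O)CCC)c2O)c1O | intermediate
12 | iodomethane | CI | starting material
13 | 2-butanoyl-6-({3-[(5-acetyl-2,4-dihydroxy-3,3-dimethyl-6-oxocyclohexa-1,4-dien-1-yl)methyl]-5-butanoyl-2,4,6-trihydroxyphenyl}methyl)-3,5-dihydroxy-4,4-dimethylcyclohexa-2,5-dien-1-one | CCCC(=O)C1=C(O)C(C)(C)C(O)=C(Cc2c(O)c(CC3=C(O)C(C)(C)C(O)=C(C(C)=O)C3=O)c(O)c(C(=O)CCC)c2O)C1=O | target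

**Step count**

Total steps: 4. Longest linear sequence: 4 steps (1 → 3 → 7 → 11 → 13).

**Steps most likely to fail**

1. Step 4. Methylation may also occur at the CH2-bearing ring carbons of rings A, B or C or at oxygen, or may stop short of four methyl groups. The alkoxide may also open the methylene bridges by retro-Michael cleavage, so that ring units recombine in scrambled order. The fallback sets out from 3 and 8 and comes back to the route at 13; it puts the methyl groups on the monomers, where no bridge carbon competes and no bridge is exposed to alkoxide. Compound 3 with NaOMe/MeI (2 equiv) in MeOH should give butanoylfilicinic acid F1 after separation from other methylation congeners, and 8 should give acetylfilicinic acid F2 in the same way. F1 is aminomethylated at its single enolic CH with 4/NaOAc in MeCN to Mannich base F3, which is warmed with excess 3 to give the mixed dimer F4. F2 is converted with 4/NaOAc into Mannich base F5, which is warmed with F4 (one free aromatic CH left, on the future ring B) to give 13.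

2. Step 3. Both free positions of 7 may be aminomethylated. Ortho-quinone methide 10 may be captured by 7, 9 or 11 in place of 8, giving chain growth. The existing bridge may also exchange under warm, weakly acidic conditions. The fallback sets out from 8 and comes back at 11; it reverses the roles of the partners. Excess 8 is treated with 4/NaOAc in MeCN at rt to give 3-[(dimethylamino)methyl]-2,4,6-trihydroxyacetophenone F6, which is isolated. F6 is then warmed at 60 °C with an excess of 7, so that the monomer-derived ortho-quinone methide is captured by the dimer and over-bridging is limited by the excess of 7, which is recovered.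

3. Step 2. Bis-aminomethylation of 3 and capture of ortho-quinone methide 6 by product 7 would lead to linear oligomers that are hard to separate. The fallback sets out from 1 and comes back at 7; it forms the bridge before the acyl groups. A large excess of 1 is condensed with aqueous formaldehyde in dilute HCl at 0 °C to rt to give bis(2,4,6-trihydroxyphenyl)methane F7. Twofold Friedel–Crafts butanoylation of F7 with 2 (2 equiv, AlCl3, CH2Cl2/MeNO2, 0 °C to rt) should place one acyl group on each ring, since the first acyl group deactivates its own ring, and give 7.

**Further compounds**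

F1 | step 4 | butanoylfilicinic acid (2-butanoyl-3,5-dihydroxy-4,4-dimethylcyclohexa-2,5-dien-1-one) | CCCC(=O)C1=C(O)C(C)(C)C(O)=CC1=O
F2 | step 4 | acetylfilicinic acid (2-acetyl-3,5-dihydroxy-4,4-dimethylcyclohexa-2,5-dien-1-one) | CC(=O)C1=C(O)C(C)(C)C(O)=CC1=O
F3 | step 4 | Mannich base of F1 (2-butanoyl-6-[(dimethylamino)methyl]-3,5-dihydroxy-4,4-dimethylcyclohexa-2,5-dien-1-one) | CCCC(=O)C1=C(O)C(C)(C)C(O)=C(CN(C)C)C1=O
F4 | step 4 | mixed dimer (2-butanoyl-6-[(3-butanoyl-2,4,6-trihydroxyphenyl)methyl]-3,5-dihydroxy-4,4-dimethylcyclohexa-2,5-dien-1-one) | CCCC(=O)C1=C(O)C(C)(C)C(O)=C(Cc2c(O)cc(O)c(C(=O)CCC)c2O)C1=O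
F5 | step 4 | Mannich base of F2 (2-acetyl-6-[(dimethylamino)methyl]-3,5-dihydroxy-4,4-dimethylcyclohexa-2,5-dien-1-one) | CC(=O)C1=C(O)C(C)(C)C(O)=C(CN(C)C)C1=O
F6 | step 3 | 3-[(dimethylamino)methyl]-2,4,6-trihydroxyacetophenone | CC(=O)c1c(O)cc(O)c(CN(C)C)c1O
F7 | step 2 | bis(2,4,6-trihydroxyphenyl)methane | Oc1cc(O)c(Cc2c(O)cc(O)cc2O)c(O)c1
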